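Count the reagent.

| flask | substrate | reagent | remark | time |
|---|---|---|---|---|
| spring | 0.050 M | 0.57 equiv | run made earlier |  |
| summer | 0.050 M | 1.4 equiv | run made earlier |  |
| dawn | 0.050 M | 3.6 equiv | run made earlier |  |
| larch | 0.050 M | 0.500 equiv |  | 4.0 d |
| alder | 0.050 M | 1.00 equiv |  | 4.0 d |
| elm | 0.050 M | 2.00 equiv |  | 4.0 d |
| ash | 0.050 M | 4.00 equiv |  | 4.0 d |

| run | time / d | mono adduct / % | substrate / % |
|---|---|---|---|
| spring | 0.500 | 11.3 | 88.3 |
| spring | 1.25 | 19.2 | 80.0 |
| spring | 2.50 | 26.0 | 71.5 |
| spring | 4.00 | 32.1 | 63.9 |
| summer | 0.500 | 24.6 | 72.1 |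
| summer | 1.25 | 39.5 | 55.4 |
| summer | 2.50 | 51.0 | 40.2 |
| summer | 4.00 | 58.8 | 30.6 |
| dawn | 1.04 | 59.3 | 24.5 |
| dawn | 2.08 | 62.7 | 10.5 |
| dawn | 3.00 | 58.7 | 4.5 |
| dawn | 4.00 | 53.5 | 3.5 |

(standard deviation of a reading: 0.5 percentage points)

1. amount of mono adduct at the end, in percent of the substrate charged for larch, alder, elm, ash, in this order
2. how that number moves from the first to the last of them (hardly changes / falls all the way / falls, then rises / rises, then falls / rises all the way)

- "hardly changes" means that all values lie within two and a half points (for a concentration: within two and a half percent of the largest)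

Reagent is the limiting reagent in larch, charged at 0.500 equiv. With the main step by itself, substrate + reagent to mono adduct, one reagent makes one mono adduct, so the reagent balance puts the ceiling for larch at 50.0 % of the substrate charged.

The next step is mono adduct + reagent, and the dawn run shows it: mono adduct falls from 62.7 % at 2.08 d to 53.5 % at 4.00 d. The gap left by the two readings is counted here as product that took two reagents. In the spring run at 4.00 d that gap is 4 percentage points, so reagent taken up comes to 40.1 % of the substrate charged, and mono adduct is 80.0 % of that. This addition lowers the larch number to 40.0 %.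

The last addition is reagent that stays untaken. In the spring run 70.4 % of the charge is taken up: reagent taken up over reagent charged is the taken share. Read the same way, it is 57.1 % in the summer run and 38.8 % in the dawn run, so across these runs it falls as the charge grows. My own reckoning for larch, with the spring share, is 28.2 %. The summer run ends higher than both its neighbours, so the row should rise, then fall.

The forecast says 29 %, 47 %, 63 %, 50 % and rises, then falls; its larch value stands higher than my 28.2 %, and at the top charge it holds that “the mono has passed its maximum and is being consumed”.

The flasks give 29.2 %, 48.4 %, 62.9 %, 49.3 %, and rises, then falls, so the forecast held.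

    substrate + reagent → other mono adduct (k = 7.80 × 10⁻⁶ M⁻¹ s⁻¹)
    reagent ⇌ dormant form (K = 0.960, k = 1.30 × 10⁻⁵ s⁻¹)
    reagent + other mono adduct → double product (k = 4.40 × 10⁻⁵ M⁻¹ s⁻¹)
    substrate + reagent → mono adduct (k = 1.40 × 10⁻⁴ M⁻¹ s⁻¹)
    reagent + mono adduct → double product (k = 3.00 × 10⁻⁵ M⁻¹ s⁻¹)

Larch holds a dormant form that the number doesn't show: it ends with c(dormant form) = 0.00448 M beside 15 % of its reagent charge left free, so its taken share is 66.9 %, against the spring 70.4 %. Alder, charged between spring and summer, has 61.2 %, between their 70.4 % and 57.1 %. In larch at 4.00 d, the main step uses reagent more slowly than the forward step to dormant form, at 0.37 of its rate.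

The numbers in the tables stem from a simulated flask for substances that don't exist; noise was put on by code.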